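all flasks: starting material 0.30 M
- eta: reagent in the second phase 0.45 M; the very flask that is asked about, followed so far
- flask: reagent in the second phase 0.450 M; time 6.0 min; volume of the second phase over the first 1.0

eta run (percent of the starting material charged)

| time / min | target / % | starting material / % |
|---|---|---|
| 0.167 | 2.0 | 99.1 |
| 0.500 | 5.6 | 94.0 |
| 0.833 | 8.8 | 90.8 |
| 1.33 | 14.1 | 87.1 |
| 2.00 | 18.2 | 81.8 |
| 2.50 | 20.6 | 77.9 |
| 3.00 | 24.1 | 73.8 |

(each reading ± 0.5 percentage points)

- in the second phase: reagent in the second phase; everything else is in the first
- charges count per volume of the first phase; a concentration in a rate is the amount of a species over the volume of its own phase; every rate counts per litre of the first phase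
- steps that have been proposed: reagent in the reaction phase <-> reagent in the second phase; starting material + reagent in the reaction phase -> target; reagent in the reaction phase + target -> over-reacted product; reagent in the reaction phase <-> dormant form
- the earlier runs hold the two phases in the same ratio of volumes as the flask asked about

* the target standing at 6.0 min, as a percentage of the starting material charged
* the change that raises the amount of target at 6.0 min, in percent of the starting material charged most ("none" if none brings more than 2 percentage points) (birch / larch / none)
* amount of target at 6.0 min, in percent of the starting material charged, after birch

**Main step.** If you trust readings and little else, start from the eta run, which is this flask followed to 3.00 min. Hold the reagent constant, the pseudo-first-order view. Starting material at 73.8% gives 0.101 /min. Carried to 6.0 min, that makes 45.5% target.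

**Falling reagent.** But reagent is used. Count the reagent pool: the unreacted reagent in the second phase, in the reaction phase and in the dormant form, taken together. It starts at 0.450 M and loses what the starting material loses, plus what over-reaction takes, which I set aside here. Write the loss as a constant times starting material times pool. The integrated second-order law turns the same reading into the pool constant, 0.249 /M/min. The 2.00 min reading gives 0.238 /M/min, close to it, so hold it. Starting material at 6.0 min becomes 57.1%, and target 42.9%.

**Over-reaction.** The balance at 3.00 min lacks 2.10%, a loose reading with 0.5 percentage points on each term. Reagent feeds both steps, so it cancels per unit of conversion. Target grows with conversion, so let over-reacted product grow with its square. That gives 5.64% and leaves 37.3% target. This is my number.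

**The changes.** Transfer and the dormant form sit inside the constant. The mean target slope up to 0.167 min is twice the late slope, so no lag shows, and I expect birch to stay near 37.3%. Doubling the pool gives larch 54.1%.

**The result.** The forecast, a little above my number, says 38.5%, larch, and 40% after birch: “Doubling transfer should change little”. The flask gives 37.2%. The change that raises the target most is larch, by 15 points. Birch adds 0.11 points and stands at 37.3%.

    reagent in the reaction phase ⇌ reagent in the second phase, rate k1*([reagent in the reaction phase] - [reagent in the second phase]/K1) per volume of the first phase (partition coefficient = 0.830, kL = 0.160 /s)
    starting material + reagent in the reaction phase → target (k = 0.0110 /M/s)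
    reagent in the reaction phase + target → over-reacted product (k = 0.00420 /M/s)
    reagent in the reaction phase ⇌ dormant form (K = 0.960, k = 0.0260 /s)

**Longer reading.** At 6.00 min my 57.1% starting material stands against 58.5% in this flask, and my 5.64% over-reacted product against 4.32%. Now read the same charge at 15 min. The pool constant 0.249 /M/min gives starting material 30.8%, over-reacted product 14.7% and target 54.6%. That flask shows 34.1%, 13.8% and 52.1%, so my target there stands 2.5 points high.

Readings and results were computed on assumed constants.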